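## Analysis of the target

Broussoflavonol G (21) is a flavonol: a 4H-chromen-4-one (fused rings A and C) with a hydroxyl at C3 and an aryl ring B at C2. Ring A is a phloroglucinol unit with hydroxyls at C5 and C7 and a 3-methylbut-2-enyl (prenyl) group at C8. Ring B carries a catechol at C4' and C5' and two neighbouring prenyl groups at C2' and C3', so that C6' is its only unsubstituted carbon. There is no stereocentre and the three trisubstituted alkenes have no geometry to control, so every difficulty is one of regiochemistry and functional-group tolerance. The sensitive groups are the five acidic hydroxyls (the catechol is easily oxidised) and the prenyl alkenes at C8 and C3', each ortho to a phenol (O7, O4') that adds to it under acid to form a chroman; hydrogenolysis, strong acids and electrophilic oxidants are therefore excluded late in the route. The hard points are placing one prenyl at C8 and not at the equally activated C6, building the crowded C1'–C2'–C3' array on ring B, and closing ring C beside the C2' substituent. The route rests on two positional relationships: C8 is para to the C5 oxygen across ring A and C3' is ortho to the C4' oxygen on ring B, so both prenyl groups can be attached to oxygen first and carried to carbon by sigmatropic shifts. C2' has only carbon neighbours and no such handle, so its prenyl group must be put on by carbon–carbon coupling before ring C is built.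

## Retrosynthetic reasoning

21 from 20. The last disconnection is of three acetal C–O bonds: the methoxymethyl (MOM) ethers at O3, O7 and O5'. They are chosen because they survive base, alkaline peroxide, semi-hydrogenation and a mild Lewis acid, and come off with dilute acid. O5 and O4' are already free in 20.

20 from 17. The C8–CH2 and C3'–CH2 bonds are cut and each prenyl group is returned to the oxygen from which a sigmatropic shift can deliver it: O5 as a prenyl ether, O4' as a 1,1-dimethylallyl ether. These are the only two prenyl groups with an oxygen in the right relation; the C2' prenyl has none and stays. The gain is two C–C bonds from simple O-alkylations, with the two phenols freed in the same event. Forward, the reaction must reach C8 and not stop at C6, and must give the normal prenyl orientation at both carbons.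

17 from 16. The vinyl group of the tertiary ether is traced back to an ethynyl group. The tertiary allyl aryl ether rearranges and ionises at modest temperature, whereas the propargyl ether is robust, so the alkene is unmasked only immediately before the key step.

16 from 15. The O3 acetal bond is cut. The enolic 3-hydroxyl has to be capped so that it neither competes for the Lewis acid nor is oxidised during heating.

15 from 13. Ring C is opened at O1–C2 and the C3 oxygen is removed, leading to 2'-hydroxychalcone 13. One oxidative cyclisation then has to form both bonds.

13 from 4 and 12. The Cα=Cβ bond is cut by a retro-aldol condensation. This splits the molecule into a ring A ketone and a ring B aldehyde of similar size, each carrying its prenyl unit in final or masked form.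

4 from 2 and 3, and 2 from 1. Two O-alkyl bonds are cut. The three hydroxyls of 1 are told apart by acidity and by hydrogen bonding to the acetyl group, so no extra protecting group is needed.

12 from 10 and 11. The O4–C(tertiary) bond is cut; the phenol para to the formyl group is the nucleophile.

10 from 8 and 9. The aryl C2–CH2 bond is cut at the position marked by bromine; a cross-coupling brings in the prenyl group that has no oxygen neighbour.

8 from 6 (through 7), and 6 from 5. The acetal on O5 is removed and the catechol is traced to the dimethyl ether 5. Forward, the two catechol oxygens must be distinguished; the formyl group para to O4 makes that possible.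

## Alternatives that were turned down

Alternative 1: The disconnection is ring A itself, with the C7–C8, C8a–C4a and C6–C7 bonds made by a Danheiser benzannulation. In the forward key step 3-ethoxycyclobut-2-en-1-one A2 opens on heating to a vinylketene, which adds (2+2) to siloxyalkyne A3; a four-electron ring opening and a six-electron closure then give phenol A1. In A1 the prenyl group sits between a free hydroxyl (future O7) and a silyl ether (future O1), and the third oxygen is an ethyl ether (future O5).
- For it: the connectivity of the alkyne fixes the prenyl group between two oxygens, so the C6/C8 question never arises, and the three oxygens come out differentiated. On regiochemical certainty at C8 this plan is stronger than a rearrangement that depends on a Cope shift outrunning enolisation.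
- Against it: it addresses one of three prenyl positions and leaves ring B untouched. A1 must still be acylated at the carbon between the silyl and ethyl ethers (future C4a) in competition with the other free ring carbon. The O5 ethyl ether would later need boron or aluminium halides or thiolates, which prenyl groups beside phenols do not survive. A3 takes several steps to make, against two steps from commercial 1 to ketone 4.
- Comparison: the chosen plan gives up built-in C8 selectivity for a purchased ring A, a prenyl group installed as an ether, and one thermal step that also serves ring B.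

Alternative 2: The disconnection is the C2–C1' bond between rings C and B, made by intramolecular direct arylation. In the forward key step zerovalent palladium inserts into the C1'–Br bond of bromo ester A5 (a chromon-3-yl 2-bromobenzoate), the aryl palladium unit palladates the chromone C2–H, and reductive elimination forms C2–C1' while closing a six-membered lactone to give A4.
- For it: the two halves are joined late, the hindered C2–C1' bond is made intramolecularly, and ring C exists from the start, so the oxidative chalcone cyclisation with its five-membered side path is avoided. On convergence and on that point it is at least as strong as the chosen plan.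
- Against it: the tether carbonyl ends on C2', where the target has a prenyl group. The lactone of A4 would have to be opened, reduced to the benzylic level beside the chromone carbonyl and coupled with an isobutenyl nucleophile, which means three or more late steps on a crowded flavonol. The acid half of A5 is a pentasubstituted benzene with a prenyl group next to the carboxyl, so the contiguous ring B problem is moved into a starting material and not solved. The C8 and C3' prenyl groups must already be present, and aryl palladium intermediates can add to prenyl alkenes.
- Comparison: the chosen plan forms ring C from 4 and 12 in two steps with the C2' prenyl as a spectator and spends its key step on the C–prenyl bonds, which are the real difficulty.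

Alternative 3: The disconnection is of both ring B side-chain bonds, C2'–CH2 and C3'–CH2, back to a C2'–C3' aryne. In the forward key step fluoride removes the silyl group of silyl triflate A7 and triflate leaves; the aryne inserts into the allyl palladium species formed from allyl chloride A8 and zerovalent palladium, and transmetalation with allyltributylstannane A9 followed by reductive elimination gives diallyl acetal A6.
- For it: the two neighbouring carbon substituents, the most crowded part of the molecule, are placed in one operation without any ortho oxygen, and because both termini receive the same group the orientation of the aryne does not matter. For C2', where the chosen route needs a separate cross-coupling, this is the more direct answer.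
- Against it: the groups delivered are allyl, not prenyl, since substituted allyl partners would scramble between linear and branched ends at the η3-allyl palladium stage; a double olefin cross-metathesis is then needed on A6. A7 is a pentasubstituted arene whose silyl, triflate, acetal and two MOM groups require a multistep preparation from a trioxygenated benzaldehyde. The acetal must later be removed without loss of the MOM ethers, and the C8 prenyl of ring A is still left to a rearrangement.
- Comparison: the chosen plan reaches aldehyde 12 from 5 in four steps and sets two of the three C-prenyl bonds in one thermal step.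

Key step: step 11

Remarks on the chemistry: flavone numbering is used (ring A C5–C8, ring C O1–C4, ring B primed); prenyl = 3-methylbut-2-en-1-yl, MOM = methoxymethyl. Stannane 9 is assumed to be purchased. Eu(fod)3 = tris(6,6,7,7,8,8,8-heptafluoro-2,2-dimethyloctane-3,5-dionato)europium.

## Route

Step 1
Reactants: 1 2,4,6-trihydroxyacetophenone
Product: 2 1-[2,6-dihydroxy-4-(methoxymethoxy)phenyl]ethan-1-one
Conditions: MOMCl (1.0 equiv), K2CO3, acetone, 0 °C → rt
Reagents that add atoms: chloromethyl methyl ether (MOMCl), COCCl
Why: Williamson-type O-alkylation; the C4 hydroxyl is the most acidic and the only one not held in a hydrogen bond to the acetyl group, so one equivalent of electrophile should go there, and the doubly protected by-product is separable.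

Step 2
Reactants: 2 1-[2,6-dihydroxy-4-(methoxymethoxy)phenyl]ethan-1-one; 3 prenyl bromide (1-bromo-3-methylbut-2-ene)
Product: 4 1-[2-hydroxy-4-(methoxymethoxy)-6-(3-methylbut-2-en-1-yloxy)phenyl]ethan-1-one
Conditions: K2CO3, acetone, reflux
Reagents that add atoms: none
Why: Williamson ether synthesis; the two ortho hydroxyls are equivalent, and after the first alkylation the remaining one is locked in a strong hydrogen bond to the carbonyl and resists a second alkylation, while carbonate in acetone favours O- over C-prenylation.

Step 3
Reactants: 5 2-bromo-4,5-dimethoxybenzaldehyde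
Product: 6 2-bromo-4,5-dihydroxybenzaldehyde
Conditions: BBr3, CH2Cl2, −78 °C → rt; H2O
Reagents that add atoms: none
Why: Lewis-acid cleavage of aryl methyl ethers (boron coordinates the ether oxygen, bromide removes the methyl group by SN2); the aldehyde and aryl bromide are inert and no acid-sensitive group is present yet.

Step 4
Reactants: 6 2-bromo-4,5-dihydroxybenzaldehyde
Product: 8 2-bromo-4-hydroxy-5-(methoxymethoxy)benzaldehyde, via disodium catecholate 7 (not isolated)
Conditions: NaH (2.1 equiv), DMF, 0 °C; MOMCl (1.0 equiv), −20 → 0 °C; aq. HCl to pH 5
Reagents that add atoms: chloromethyl methyl ether (MOMCl), COCCl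
Why: Regioselective monoalkylation of a catecholate dianion; in 7 the C4 phenoxide is delocalised into the para formyl group and is the weaker nucleophile, so the single equivalent of electrophile should be taken by the C5 oxygen and the C4 oxygen is recovered as the phenol on acidification.

Step 5
Reactants: 8 2-bromo-4-hydroxy-5-(methoxymethoxy)benzaldehyde; 9 tributyl(3-methylbut-2-en-1-yl)stannane
Product: 10 4-hydroxy-5-(methoxymethoxy)-2-(3-methylbut-2-en-1-yl)benzaldehyde
Conditions: Pd(PPh3)4 (5 mol%), DMF, 90 °C, Ar
Reagents that add atoms: none
Why: Stille cross-coupling; zerovalent palladium inserts into the C–Br bond activated by the ortho formyl group, the allylic stannane transmetalates, and reductive elimination at the unsubstituted CH2 terminus of the allyl ligand should give the linear prenyl arene, with aldehyde, acetal and free phenol tolerated under neutral conditions.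

Step 6
Reactants: 10 4-hydroxy-5-(methoxymethoxy)-2-(3-methylbut-2-en-1-yl)benzaldehyde; 11 3-chloro-3-methylbut-1-yne
Product: 12 5-(methoxymethoxy)-4-(2-methylbut-3-yn-2-yloxy)-2-(3-methylbut-2-en-1-yl)benzaldehyde
Conditions: DBU, CuCl2·2H2O (1 mol%), MeCN, 0 °C
Reagents that add atoms: none
Why: Copper-catalysed propargylic etherification; the copper-activated tertiary propargylic chloride ionises and the phenoxide adds at the tertiary carbon, a reaction that works best with electron-poor phenols such as this para-formyl phenol and runs far below the temperature of any propargyl Claisen shift.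

Step 7
Reactants: 4 1-[2-hydroxy-4-(methoxymethoxy)-6-(3-methylbut-2-en-1-yloxy)phenyl]ethan-1-one; 12 5-(methoxymethoxy)-4-(2-methylbut-3-yn-2-yloxy)-2-(3-methylbut-2-en-1-yl)benzaldehyde
Product: 13 (E)-1-[2-hydroxy-4-(methoxymethoxy)-6-(3-methylbut-2-en-1-yloxy)phenyl]-3-[5-(methoxymethoxy)-4-(2-methylbut-3-yn-2-yloxy)-2-(3-methylbut-2-en-1-yl)phenyl]prop-2-en-1-one
Conditions: KOH, EtOH, rt
Reagents that add atoms: none
Why: Claisen–Schmidt condensation; only ketone 4 can enolise, the aldehyde cannot, and E1cB loss of water gives the conjugated E-enone, while ethers, acetals and the terminal alkyne are stable to hydroxide.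

Step 8
Reactants: 13 (E)-2'-hydroxychalcone from step 7
Product: 15 3-hydroxy-7-(methoxymethoxy)-2-[5-(methoxymethoxy)-4-(2-methylbut-3-yn-2-yloxy)-2-(3-methylbut-2-en-1-yl)phenyl]-5-(3-methylbut-2-en-1-yloxy)-4H-chromen-4-one, via trans-dihydroflavonol 14 (not isolated)
Conditions: 30% aq. H2O2, aq. NaOH, MeOH–THF, 0 °C → rt
Reagents that add atoms: hydrogen peroxide, OO
Why: Algar–Flynn–Oyamada oxidative cyclisation; alkaline peroxide oxidises the enone while the 2'-phenoxide closes ring C at the β-carbon (six-membered mode) to 14, whose trans relative configuration is lost when it is dehydrogenated in the same flask to the flavonol. The nucleophilic oxidant leaves isolated alkenes and the alkyne alone, and low temperature is used to disfavour the five-membered (aurone) path that a 6'-alkoxy group promotes.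

Step 9
Reactants: 15 3-hydroxyflavone from step 8
Product: 16 3,7-bis(methoxymethoxy)-2-[5-(methoxymethoxy)-4-(2-methylbut-3-yn-2-yloxy)-2-(3-methylbut-2-en-1-yl)phenyl]-5-(3-methylbut-2-en-1-yloxy)-4H-chromen-4-one
Conditions: MOMCl, K2CO3, acetone, 50 °C
Reagents that add atoms: chloromethyl methyl ether (MOMCl), COCCl
Why: O-alkylation of the only free hydroxyl, the acidic enolic 3-OH, as its MOM ether; this removes a competing chelation site and an oxidisable enol before the Lewis-acid step.

Step 10
Reactants: 16 alkyne from step 9
Product: 17 3,7-bis(methoxymethoxy)-2-[5-(methoxymethoxy)-4-(2-methylbut-3-en-2-yloxy)-2-(3-methylbut-2-en-1-yl)phenyl]-5-(3-methylbut-2-en-1-yloxy)-4H-chromen-4-one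
Conditions: H2 (1 atm), Lindlar catalyst (Pd on CaCO3 poisoned with Pb(OAc)2), quinoline, EtOAc, rt
Reagents that add atoms: none
Why: Lindlar semi-hydrogenation; the poisoned palladium surface adds one equivalent of hydrogen to the terminal alkyne and stops at the alkene, and the trisubstituted prenyl alkenes, the allylic aryl ether and the chromone double bond should not be reduced.

Step 11
Reactants: 17 bis-ether from step 10
Product: 20 5-hydroxy-2-[4-hydroxy-5-(methoxymethoxy)-2,3-bis(3-methylbut-2-en-1-yl)phenyl]-3,7-bis(methoxymethoxy)-8-(3-methylbut-2-en-1-yl)-4H-chromen-4-one, via ring A C6 dienone 18 (not isolated), via monorearranged 8-prenylflavone 19 (not isolated)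
Conditions: Eu(fod)3 (20 mol%), NaHCO3, PhCl, 90 → 110 °C, Ar
Reagents that add atoms: none
Why: Trivalent europium in Eu(fod)3 binds the C4 carbonyl and the C5 ether oxygen, weakens the O5–CH2 bond and triggers a (3,3) Claisen shift that places the allyl unit on C6 in inverted form, giving dienone 18. Held in the keto form by the chelate, 18 undergoes a second (3,3) shift (Cope) in which the C6–C(CH3)2 bond breaks and the terminal CH2 bonds to C8, so the unit arrives in normal prenyl orientation, and enolisation then restores ring A with a hydrogen-bonded 5-OH (19). Independently, the tertiary ether at O4' undergoes an aromatic Claisen shift through a six-membered chair-like transition state to C3', and tautomerisation gives the 4'-phenol with a normal prenyl group. The closest known reactions are the europium-catalysed para-Claisen–Cope rearrangement of 5-O-prenylflavonoids and the Claisen rearrangement of aryl 1,1-dimethylallyl ethers to ortho-prenylphenols. Two aryl–CH2 bonds (at C8 and C3') are formed; no ring is closed and no stereocentre is created, because the C6 centre of 18 is lost on rearomatisation. The step needs C8 over C6 on ring A, which is secured by the Cope shift outrunning enolisation of 18 under europium chelation and by C8 being the only position para to O5; on ring B it needs C3' only, which is the sole unsubstituted ortho position because C5' carries the MOM ether. The gem-dimethyl group of the tertiary ether lowers the barrier of the ring B shift into the temperature range of the catalysed ring A sequence, and NaHCO3 keeps adventitious acid from ionising that ether or cyclising the new ortho-prenylphenols.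

Step 12
Reactants: 20 rearranged tris-MOM ether from step 11
Product: 21 broussoflavonol G, 2-[4,5-dihydroxy-2,3-bis(3-methylbut-2-en-1-yl)phenyl]-3,5,7-trihydroxy-8-(3-methylbut-2-en-1-yl)-4H-chromen-4-one
Conditions: 3 M aq. HCl, MeOH, 50 °C
Reagents that add atoms: none
Why: Acid-catalysed acetal solvolysis; protonation and transfer of the methoxymethyl group to methanol frees O3, O7 and O5', and dilute acid, moderate temperature and short contact should limit addition of the neighbouring phenols to the prenyl alkenes.

## Compound list

1 | 2,4,6-trihydroxyacetophenone | CC(=O)c1c(O)cc(O)cc1O | starting material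
2 | 1-[2,6-dihydroxy-4-(methoxymethoxy)phenyl]ethan-1-one | CC(=O)c1c(O)cc(OCOC)cc1O | intermediate
3 | prenyl bromide (1-bromo-3-methylbut-2-ene) | CC(C)=CCBr | starting material
4 | 1-[2-hydroxy-4-(methoxymethoxy)-6-(3-methylbut-2-en-1-yloxy)phenyl]ethan-1-one | CC(=O)c1c(O)cc(OCOC)cc1OCC=C(C)C | intermediate
5 | 2-bromo-4,5-dimethoxybenzaldehyde | COc1cc(Br)c(C=O)cc1OC | starting material
6 | 2-bromo-4,5-dihydroxybenzaldehyde | O=Cc1cc(O)c(O)cc1Br | intermediate
7 | disodium 4-bromo-5-formylbenzene-1,2-diolate (catecholate dianion of 6) | [Na+].[Na+].[O-]c1cc(Br)c(C=O)cc1[O-] | intermediate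
8 | 2-bromo-4-hydroxy-5-(methoxymethoxy)benzaldehyde | O=Cc1cc(OCOC)c(O)cc1Br | intermediate
9 | tributyl(3-methylbut-2-en-1-yl)stannane | CCCC[Sn](CCCC)(CCCC)CC=C(C)C | starting material
10 | 4-hydroxy-5-(methoxymethoxy)-2-(3-methylbut-2-en-1-yl)benzaldehyde | O=Cc1cc(OCOC)c(O)cc1CC=C(C)C | intermediate
11 | 3-chloro-3-methylbut-1-yne | C#CC(C)(C)Cl | starting material
12 | 5-(methoxymethoxy)-4-(2-methylbut-3-yn-2-yloxy)-2-(3-methylbut-2-en-1-yl)benzaldehyde | O=Cc1cc(OCOC)c(OC(C)(C)C#C)cc1CC=C(C)C | intermediate
13 | (E)-1-[2-hydroxy-4-(methoxymethoxy)-6-(3-methylbut-2-en-1-yloxy)phenyl]-3-[5-(methoxymethoxy)-4-(2-methylbut-3-yn-2-yloxy)-2-(3-methylbut-2-en-1-yl)phenyl]prop-2-en-1-one | O=C(/C=C/c1cc(OCOC)c(OC(C)(C)C#C)cc1CC=C(C)C)c1c(O)cc(OCOC)cc1OCC=C(C)C | intermediate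
14 | rac-(2R,3R)-3-hydroxy-7-(methoxymethoxy)-2-[5-(methoxymethoxy)-4-(2-methylbut-3-yn-2-yloxy)-2-(3-methylbut-2-en-1-yl)phenyl]-5-(3-methylbut-2-en-1-yloxy)chroman-4-one (trans-dihydroflavonol; one enantiomer drawn) | CC(C)=CCc1cc(OC(C)(C)C#C)c(OCOC)cc1[C@@H]2[C@H](C(=O)c3c(OCC=C(C)C)cc(OCOC)cc3O2)O | intermediate
15 | 3-hydroxy-7-(methoxymethoxy)-2-[5-(methoxymethoxy)-4-(2-methylbut-3-yn-2-yloxy)-2-(3-methylbut-2-en-1-yl)phenyl]-5-(3-methylbut-2-en-1-yloxy)-4H-chromen-4-one | COCOc1cc(OCC=C(C)C)c2c(=O)c(O)c(-c3cc(OCOC)c(OC(C)(C)C#C)cc3CC=C(C)C)oc2c1 | intermediate
16 | 3,7-bis(methoxymethoxy)-2-[5-(methoxymethoxy)-4-(2-methylbut-3-yn-2-yloxy)-2-(3-methylbut-2-en-1-yl)phenyl]-5-(3-methylbut-2-en-1-yloxy)-4H-chromen-4-one | COCOc1cc(OCC=C(C)C)c2c(=O)c(OCOC)c(-c3cc(OCOC)c(OC(C)(C)C#C)cc3CC=C(C)C)oc2c1 | intermediate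
17 | 3,7-bis(methoxymethoxy)-2-[5-(methoxymethoxy)-4-(2-methylbut-3-en-2-yloxy)-2-(3-methylbut-2-en-1-yl)phenyl]-5-(3-methylbut-2-en-1-yloxy)-4H-chromen-4-one | COCOc1cc(OCC=C(C)C)c2c(=O)c(OCOC)c(-c3cc(OCOC)c(OC(C)(C)C=C)cc3CC=C(C)C)oc2c1 | intermediate
18 | rac-3,7-bis(methoxymethoxy)-2-[5-(methoxymethoxy)-4-(2-methylbut-3-en-2-yloxy)-2-(3-methylbut-2-en-1-yl)phenyl]-6-(2-methylbut-3-en-2-yl)-4H-chromene-4,5(6H)-dione (ring A C6 dienone) | COCOC1=CC2=C(C(=O)C1C(C)(C)C=C)C(=O)C(OCOC)=C(c1cc(OCOC)c(OC(C)(C)C=C)cc1CC=C(C)C)O2 | intermediate
19 | 5-hydroxy-3,7-bis(methoxymethoxy)-2-[5-(methoxymethoxy)-4-(2-methylbut-3-en-2-yloxy)-2-(3-methylbut-2-en-1-yl)phenyl]-8-(3-methylbut-2-en-1-yl)-4H-chromen-4-one | COCOc1cc(O)c2c(=O)c(OCOC)c(-c3cc(OCOC)c(OC(C)(C)C=C)cc3CC=C(C)C)oc2c1CC=C(C)C | intermediate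
20 | 5-hydroxy-2-[4-hydroxy-5-(methoxymethoxy)-2,3-bis(3-methylbut-2-en-1-yl)phenyl]-3,7-bis(methoxymethoxy)-8-(3-methylbut-2-en-1-yl)-4H-chromen-4-one | COCOc1cc(O)c2c(=O)c(OCOC)c(-c3cc(OCOC)c(O)c(CC=C(C)C)c3CC=C(C)C)oc2c1CC=C(C)C | intermediate
21 | broussoflavonol G | CC(C)=CCc1c(-c2oc3c(CC=C(C)C)c(O)cc(O)c3c(=O)c2O)cc(O)c(O)c1CC=C(C)C | target

## Step count and risk

Total step count: 12. Longest linear sequence: 10 steps (steps 3 to 12, from 5); the ring A branch (steps 1 and 2) joins at step 7.

Least certain steps:

**Step 11 (key step).** Two processes are most likely to go wrong.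
- On ring A, dienone 18 may tautomerise before the Cope shift, leaving the allyl unit at C6 in its inverted 1,1-dimethylallyl form.
- On ring B, the tertiary allyl ether may ionise on the Lewis acid with loss of the allyl group, or the freed ortho-prenylphenols may cyclise to chromans if heating is prolonged to finish the slower of the two events.

Both arise because one set of conditions has to serve two shifts with different demands. The fallback runs the shifts one at a time, each under its own conditions. It sets out from alkyne 16, which is treated with Eu(fod)3 and NaHCO3 in PhCl at 85 °C; the propargyl ether is inert at that temperature, so only the ring A Claisen–Cope sequence should occur, giving 5-hydroxy-3,7-bis(methoxymethoxy)-2-[5-(methoxymethoxy)-4-(2-methylbut-3-yn-2-yloxy)-2-(3-methylbut-2-en-1-yl)phenyl]-8-(3-methylbut-2-en-1-yl)-4H-chromen-4-one F1. Lindlar semi-hydrogenation of F1 gives 19, isolated this time, and heating 19 without Lewis acid (N,N-diethylaniline, 130 °C) effects the ring B Claisen shift and comes back to the route at 20.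

**Step 8.** The phenoxide may close on the α-carbon of the oxidised enone (five-membered mode) and not on the β-carbon, because the 6'-alkoxy group and the ortho-prenyl group twist the enone out of plane; dehydrogenation of 14 may also stall. The fallback closes ring C before the oxygen is introduced, so the five-membered mode is not available.
- It sets out from 13, which cyclises by oxa-Michael addition (NaOAc, EtOH, reflux) to rac-7-(methoxymethoxy)-2-[5-(methoxymethoxy)-4-(2-methylbut-3-yn-2-yloxy)-2-(3-methylbut-2-en-1-yl)phenyl]-5-(3-methylbut-2-en-1-yloxy)chroman-4-one F2.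
- Soft enolisation (TMSOTf, Et3N, CH2Cl2, −78 → 0 °C) gives the silyl enol ether rac-trimethyl{[7-(methoxymethoxy)-2-[5-(methoxymethoxy)-4-(2-methylbut-3-yn-2-yloxy)-2-(3-methylbut-2-en-1-yl)phenyl]-5-(3-methylbut-2-en-1-yloxy)-2H-chromen-4-yl]oxy}silane F3.
- Rubottom oxidation of F3 with 2-(phenylsulfonyl)-3-phenyloxaziridine (which leaves isolated alkenes and the alkyne alone, and attacks anti to the C2 aryl group), followed by aqueous citric acid, comes back to the route at 14, which is dehydrogenated to 15 with alkaline H2O2 as in the second stage of step 8.

**Step 4.** Site selectivity between the two phenoxide oxygens may be poor, or double alkylation may occur, because MOMCl is a very reactive and weakly discriminating electrophile; the catecholate is also air-sensitive. The fallback replaces kinetic discrimination in the dianion by a temporary block on O4.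
- It sets out from 6, whose more acidic para hydroxyl is alkylated as the monoanion (4-methoxybenzyl chloride, NaHCO3, NaI, DMF, 40 °C) to give 2-bromo-5-hydroxy-4-(4-methoxybenzyloxy)benzaldehyde F4.
- MOMCl and i-Pr2NEt give 2-bromo-5-(methoxymethoxy)-4-(4-methoxybenzyloxy)benzaldehyde F5.
- Oxidative removal of the 4-methoxybenzyl group (DDQ, CH2Cl2–H2O), done before any prenyl group is present, comes back to the route at 8.

**Step 5.** Allyl transposition at palladium may give the branched 1,1-dimethylallyl isomer, a palladium hydride may move the double bond into conjugation with the ring, and the acidic phenol may protonate stannane 9. The fallback builds the prenyl group in two stages. It sets out from 8, which is coupled with allyltributylstannane (A9) under the same palladium catalysis (an unsubstituted allyl group has no regiochemical ambiguity) to give 2-allyl-4-hydroxy-5-(methoxymethoxy)benzaldehyde F6. Olefin cross-metathesis of F6 with 2-methylbut-2-ene (second-generation Grubbs catalyst, CH2Cl2, 40 °C) installs the isopropylidene end and comes back to the route at 10.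

**Step 12.** The phenols freed at O7 and O4' may add to the neighbouring prenyl alkenes under Brønsted acid (chroman formation), or the alkenes may be hydrated. The fallback avoids protic acid: it sets out from 20 and transfers the three methoxymethyl groups to sulfur with ZnBr2 and propane-1-thiol in CH2Cl2 at 0 °C within minutes, arriving directly at 21. This fallback makes no new compound (F0).

## Further compounds

F1 | step 11 | 5-hydroxy-3,7-bis(methoxymethoxy)-2-[5-(methoxymethoxy)-4-(2-methylbut-3-yn-2-yloxy)-2-(3-methylbut-2-en-1-yl)phenyl]-8-(3-methylbut-2-en-1-yl)-4H-chromen-4-one | COCOc1cc(O)c2c(=O)c(OCOC)c(-c3cc(OCOC)c(OC(C)(C)C#C)cc3CC=C(C)C)oc2c1CC=C(C)C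
F2 | step 8 | rac-7-(methoxymethoxy)-2-[5-(methoxymethoxy)-4-(2-methylbut-3-yn-2-yloxy)-2-(3-methylbut-2-en-1-yl)phenyl]-5-(3-methylbut-2-en-1-yloxy)chroman-4-one | O=C1CC(c2cc(OCOC)c(OC(C)(C)C#C)cc2CC=C(C)C)Oc2cc(OCOC)cc(OCC=C(C)C)c21
F3 | step 8 | rac-trimethyl{[7-(methoxymethoxy)-2-[5-(methoxymethoxy)-4-(2-methylbut-3-yn-2-yloxy)-2-(3-methylbut-2-en-1-yl)phenyl]-5-(3-methylbut-2-en-1-yloxy)-2H-chromen-4-yl]oxy}silane | C[Si](C)(C)OC1=CC(c2cc(OCOC)c(OC(C)(C)C#C)cc2CC=C(C)C)Oc2cc(OCOC)cc(OCC=C(C)C)c21
F4 | step 4 | 2-bromo-5-hydroxy-4-(4-methoxybenzyloxy)benzaldehyde | O=Cc1cc(O)c(OCc2ccc(OC)cc2)cc1Br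
F5 | step 4 | 2-bromo-5-(methoxymethoxy)-4-(4-methoxybenzyloxy)benzaldehyde | O=Cc1cc(OCOC)c(OCc2ccc(OC)cc2)cc1Br
F6 | step 5 | 2-allyl-4-hydroxy-5-(methoxymethoxy)benzaldehyde | O=Cc1cc(OCOC)c(O)cc1CC=C
F0 | step 12 | none | none
A1 | alternative 1 | 5-ethoxy-2-(3-methylbut-2-en-1-yl)-3-(triisopropylsilyloxy)phenol | CCOc1cc(O)c(CC=C(C)C)c(O[Si](C(C)C)(C(C)C)C(C)C)c1
A2 | alternative 1 | 3-ethoxycyclobut-2-en-1-one | CCOC1=CC(=O)C1
A3 | alternative 1 | triisopropyl[(5-methylhex-4-en-1-yn-1-yl)oxy]silane | CC(C)=CCC#CO[Si](C(C)C)(C(C)C)C(C)C
A4 | alternative 2 | lactone-bridged 2-arylchromone (O3–C(=O)–C2' bridge, tetrakis-MOM ether, 8,3'-diprenyl) | O=C1Oc2c(-c4cc(OCOC)c(OCOC)c(CC=C(C)C)c41)oc3c(CC=C(C)C)c(OCOC)cc(OCOC)c3c2=O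
A5 | alternative 2 | 5,7-bis(methoxymethoxy)-8-(3-methylbut-2-en-1-yl)-4-oxo-4H-chromen-3-yl 2-bromo-4,5-bis(methoxymethoxy)-6-(3-methylbut-2-en-1-yl)benzoate | O=C(Oc1coc2c(CC=C(C)C)c(OCOC)cc(OCOC)c2c1=O)c1c(Br)cc(OCOC)c(OCOC)c1CC=C(C)C
A6 | alternative 3 | 2-[2,3-diallyl-4,5-bis(methoxymethoxy)phenyl]-1,3-dioxolane | C=CCc1c(C2OCCO2)cc(OCOC)c(OCOC)c1CC=C
A7 | alternative 3 | 3-(1,3-dioxolan-2-yl)-5,6-bis(methoxymethoxy)-2-(trimethylsilyl)phenyl trifluoromethanesulfonate | C[Si](C)(C)c1c(C2OCCO2)cc(OCOC)c(OCOC)c1OS(=O)(=O)C(F)(F)F
A8 | alternative 3 | allyl chloride | C=CCCl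
A9 | alternative 3 | allyltributylstannane | C=CC[Sn](CCCC)(CCCC)CCCC
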